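Ring A (the 5,7-dioxygenated lactone, unprimed locants; ring B primed) is disconnected across C2–C3 and C4–C4a. Backwards, O1–C2 on the phloroglucinol ring is a cationic 2-oxadiene (C2=O1+–C8a=C4a) at the formate oxidation level, and C3=C4 is a p-methoxystyrene on C3′ of the finished ring B lactone. The key step, an oxa-Povarov [4+2], exploits the arene carbon C4a ortho to O1: an orthoformate-derived aryloxycarbenium ion (ring A oxygens masked as carbonates) adds across the (E)-styryl lactone, forming both bonds in one operation and relaying the catalyst-set 4′R centre to C4. Lactol oxidation, double kinetic enolate protonation (trans,trans to cis,cis) and global deprotection complete the route.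

Key step: step 8

Assumption: acetal 19 and lactol 20 are handled as anomeric mixtures at C2 of ring A (the 2S anomers are drawn); this centre disappears in step 9.

Step 1
Reactants: 1 1,2,3,4-tetramethoxybenzene
Product: 4 2,3,4,5-tetramethoxyphenol, via aryllithium 2 (not isolated), via arylboronate 3 (not isolated)
Conditions: n-BuLi, TMEDA, THF, 0 °C; B(OMe)3, −78 °C to rt; then AcOH, 30% H2O2, 0 °C to rt
Reagents that add atoms: hydrogen peroxide, OO
Why: Directed ortho-lithiation at the only type of ring C–H (ortho to OMe), borylation and peroxide ipso-oxidation of the arylboronate should give the phenol; no stereocentre is involved.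

Step 2
Reactants: 4 2,3,4,5-tetramethoxyphenol; 5 ethyl propiolate
Product: 7 5,6,7,8-tetramethoxy-2H-chromen-2-one, via Z-acrylate ester 6 (not isolated)
Conditions: Pd(OAc)2 (5 mol %), CF3CO2H/CH2Cl2, rt
Reagents that add atoms: none
Why: Fujiwara-type Pd-catalysed trans-hydroarylation of the propiolate at the single free ring position (ortho to OH) gives the Z-acrylate, which should lactonise with loss of ethanol to the coumarin.

Step 3
Reactants: 7 5,6,7,8-tetramethoxy-2H-chromen-2-one; 8 (4-methoxyphenyl)boronic acid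
Product: 9 (4R)-5,6,7,8-tetramethoxy-4-(4-methoxyphenyl)chroman-2-one
Conditions: Rh(acac)(C2H4)2 (3 mol %), (R)-SEGPHOS, dioxane/H2O (10:1), 60 °C
Reagents that add atoms: none
Why: Hayashi–Miyaura Rh-catalysed asymmetric 1,4-addition of the arylboronic acid to the coumarin; the chiral bisphosphine–Rh aryl complex selects the enantioface of C3′=C4′ and sets C4′ as R (ligand control, the ligand enantiomer being chosen accordingly).

Step 4
Reactants: 9 (4R)-5,6,7,8-tetramethoxy-4-(4-methoxyphenyl)chroman-2-one; 10 1-[(E)-2-bromoethenyl]-4-methoxybenzene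
Product: 12 (3S,4R)-5,6,7,8-tetramethoxy-4-(4-methoxyphenyl)-3-[(E)-2-(4-methoxyphenyl)ethenyl]chroman-2-one (3,4-trans), via zinc enolate 11 (not isolated)
Conditions: LiN(SiMe3)2, THF, −78 °C; ZnCl2; then 10, Pd(dba)2 (5 mol %), P(t-Bu)3, THF, rt; then Et3N (0.1 equiv), CH2Cl2, rt
Reagents that add atoms: none
Why: Negishi-type Pd-catalysed α-alkenylation of the zinc lactone enolate with retention of the (E)-bromoalkene geometry; after base equilibration by α-reprotonation of the dienolate the styryl group should rest trans to the C4′ aryl group (thermodynamic control from C4′).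

Step 5
Reactants: 13 phloroglucinol
Product: 14 di-tert-butyl (5-hydroxy-1,3-phenylene) bis(carbonate)
Conditions: Boc2O (2.0 equiv), DMAP (5 mol %), MeCN, 0 °C to rt; separation from mono- and tris-carbonate (recycled)
Reagents that add atoms: di-tert-butyl dicarbonate, CC(C)(C)OC(=O)OC(=O)OC(C)(C)C
Why: DMAP-catalysed O-acylation of two of the three equivalent phenols (statistical) installs electron-withdrawing, hindered carbonates that lower the π-nucleophilicity of the future ring A arene for step 8.

Step 6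
Reactants: 14 di-tert-butyl (5-hydroxy-1,3-phenylene) bis(carbonate); 15 trimethyl orthoformate
Product: 16 3,5-bis(tert-butoxycarbonyloxy)phenyl dimethyl orthoformate
Conditions: 15 (15 equiv, neat), pyridinium p-toluenesulfonate (1 mol %), 70 °C, MeOH distilled off; Et3N quench, evaporation of excess 15
Reagents that add atoms: none
Why: Acid-catalysed transorthoesterification (exchange of one methoxy group for the phenol, as in the preparation of aryl dialkyl orthoformates from phenols and trialkyl orthoformates) is driven by removal of methanol, and the large excess of 15 should hold the exchange at the mono-aryl stage; no stereocentre is formed.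

Step 7
Reactants: 16 3,5-bis(tert-butoxycarbonyloxy)phenyl dimethyl orthoformate; 14 di-tert-butyl (5-hydroxy-1,3-phenylene) bis(carbonate)
Product: 17 methyl bis[3,5-bis(tert-butoxycarbonyloxy)phenyl] orthoformate
Conditions: 14 (1.0 equiv), pyridinium p-toluenesulfonate (1 mol %), toluene, reflux at 250 mbar (about 65 °C) through a Soxhlet thimble of 4 Å MS (MeOH removed); Et3N quench; filtration through basic alumina
Reagents that add atoms: none
Why: A second transorthoesterification, again pulled by removal of methanol, replaces one methoxy group of 16 by a second aryloxy group, which is the designated leaving group for step 8, because a silyl Lewis acid expels an aryloxide (the best nucleofuge at the orthoformate carbon) and 16 itself would therefore give only the dimethoxycarbenium ion.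

Step 8
Reactants: 12 (3S,4R)-5,6,7,8-tetramethoxy-4-(4-methoxyphenyl)-3-[(E)-2-(4-methoxyphenyl)ethenyl]chroman-2-one; 17 methyl bis[3,5-bis(tert-butoxycarbonyloxy)phenyl] orthoformate
Product: 20 (3R,4R)-3-[(2S,3R,4R)-5,7-bis(tert-butoxycarbonyloxy)-2-hydroxy-4-(4-methoxyphenyl)chroman-3-yl]-5,6,7,8-tetramethoxy-4-(4-methoxyphenyl)chroman-2-one, via oxocarbenium triflate 18 (not isolated), via methyl acetal 19 (not isolated)
Conditions: 17 (1.5 equiv), Me3SiOTf (1.2 equiv), 2,6-di-tert-butyl-4-methylpyridine (1.5 equiv), 4 Å MS, CH2Cl2, −78 to −40 °C; then 1 M HCl, THF, 0 °C to rt; liberated 14 recovered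
Reagents that add atoms: water, O
Why: Proposed new method: Me3SiOTf ionises 17 (loss of one aryloxide as its silyl ether) to the aryloxy(methoxy)carbenium ion 18, a cationic 2-oxadiene (C2=O1+–C8a=C4a); its carbenium carbon, the future C2 of ring A, bonds to the styrene β-carbon (C3) and the developing p-methoxybenzylic cation at C4 is captured by C4a, the arene carbon ortho to O1, giving acetal 19, which the acidic quench hydrolyses to lactol 20. The closest known reaction is the oxa-Povarov reaction (polar [4+2] of aldehyde-derived O-aryl oxocarbenium ions with styrenes to 4-aryl chromans), which has not been run with a formate-level ion, while the Prins-type addition of dialkoxycarbenium ions to styrenes is known separately. The pyran ring of ring A closes by a stepwise polar [4+2]: intermolecular Prins-type C2–C3 bond formation, then 6-membered intramolecular Friedel–Crafts alkylation at C4a. C3 is set by substrate control from C3′ (in the rotamer with H-3′ eclipsing the alkene the ion should approach anti to the C3′–C4′ bond) and C4 by suprafacial addition across the (E)-alkene, trans to the C3 substituent, which relays 4′R to 4R; the acetal centre C2 is lost in step 9. The step needs regioselectivity, secured by p-methoxy stabilisation of the C4 cation, and chemoselectivity of 18 for the alkene over arene C–H sites, secured by the two carbonates that deactivate the ring A arene towards intermolecular attack while leaving C4a reactive enough for ring closure, and by ring B being fully substituted.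

Step 9
Reactants: 20 (3R,4R)-3-[(2S,3R,4R)-5,7-bis(tert-butoxycarbonyloxy)-2-hydroxy-4-(4-methoxyphenyl)chroman-3-yl]-5,6,7,8-tetramethoxy-4-(4-methoxyphenyl)chroman-2-one
Product: 21 (3R,3′R,4R,4′R)-5,7-bis(tert-butoxycarbonyloxy)-5′,6′,7′,8′-tetramethoxy-4,4′-bis(4-methoxyphenyl)-[3,3′-bichromane]-2,2′-dione (both rings 3,4-trans)
Conditions: Ag2CO3 on Celite, toluene, 80 °C
Reagents that add atoms: none
Why: Fétizon oxidation of the lactol to the lactone is neutral and selective for the hemiacetal, so both anomers should converge on one bis-lactone with C3, C4, C3′ and C4′ untouched.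

Step 10
Reactants: 21 (3R,3′R,4R,4′R)-5,7-bis(tert-butoxycarbonyloxy)-5′,6′,7′,8′-tetramethoxy-4,4′-bis(4-methoxyphenyl)-[3,3′-bichromane]-2,2′-dione
Product: 23 (3S,3′S,4R,4′R)-5,7-bis(tert-butoxycarbonyloxy)-5′,6′,7′,8′-tetramethoxy-4,4′-bis(4-methoxyphenyl)-[3,3′-bichromane]-2,2′-dione (both rings 3,4-cis), via dilithium bis-enolate 22 (not isolated)
Conditions: LiN(SiMe3)2 (2.4 equiv), THF, −78 °C; then inverse quench into AcOH/THF, −78 °C
Reagents that add atoms: none
Why: Double enolisation erases C3 and C3′, and kinetic C-protonation of each enolate should occur on the face anti to the pseudo-axial aryl group on the neighbouring C4 (C4′), turning each ring from 3,4-trans to 3,4-cis (3S, 3′S) under substrate control from C4 and C4′.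

Step 11
Reactants: 23 (3S,3′S,4R,4′R)-5,7-bis(tert-butoxycarbonyloxy)-5′,6′,7′,8′-tetramethoxy-4,4′-bis(4-methoxyphenyl)-[3,3′-bichromane]-2,2′-dione
Product: 24 (3S,3′S,4R,4′R)-5,5′,6′,7,7′,8′-hexahydroxy-4,4′-bis(4-hydroxyphenyl)-[3,3′-bichromane]-2,2′-dione
Conditions: BBr3 (12 equiv), CH2Cl2, −78 to 0 °C; then ice-water
Reagents that add atoms: none
Why: Lewis acid-mediated cleavage of the six aryl methyl ethers and the two tert-butyl carbonates (global deprotection) runs under non-basic conditions, which should leave the enolisable cis C3 centres and both lactones intact.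

Compound list
1 | 1,2,3,4-tetramethoxybenzene | COc1ccc(OC)c(OC)c1OC | starting material
2 | (2,3,4,5-tetramethoxyphenyl)lithium | [Li]c1cc(OC)c(OC)c(OC)c1OC | intermediate
3 | dimethyl (2,3,4,5-tetramethoxyphenyl)boronate | COB(OC)c1cc(OC)c(OC)c(OC)c1OC | intermediate
4 | 2,3,4,5-tetramethoxyphenol | Oc1cc(OC)c(OC)c(OC)c1OC | intermediate
5 | ethyl propiolate | CCOC(=O)C#C | starting material
6 | ethyl (2Z)-3-(2-hydroxy-3,4,5,6-tetramethoxyphenyl)prop-2-enoate | CCOC(=O)/C=C\c1c(O)c(OC)c(OC)c(OC)c1OC | intermediate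
7 | 5,6,7,8-tetramethoxy-2H-chromen-2-one | O=c1ccc2c(OC)c(OC)c(OC)c(OC)c2o1 | intermediate
8 | (4-methoxyphenyl)boronic acid | COc1ccc(cc1)B(O)O | starting material
9 | (4R)-5,6,7,8-tetramethoxy-4-(4-methoxyphenyl)chroman-2-one | O=C1C[C@H](c2ccc(OC)cc2)c2c(OC)c(OC)c(OC)c(OC)c2O1 | intermediate
10 | 1-[(E)-2-bromoethenyl]-4-methoxybenzene | COc1ccc(/C=C/Br)cc1 | starting material
11 | chlorozinc enolate of 9 | Cl[Zn]OC1=C[C@H](c2ccc(OC)cc2)c2c(OC)c(OC)c(OC)c(OC)c2O1 | intermediate
12 | (3S,4R)-5,6,7,8-tetramethoxy-4-(4-methoxyphenyl)-3-[(E)-2-(4-methoxyphenyl)ethenyl]chroman-2-one | O=C1[C@@H](/C=C/c2ccc(OC)cc2)[C@H](c2ccc(OC)cc2)c2c(OC)c(OC)c(OC)c(OC)c2O1 | intermediate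
13 | phloroglucinol (benzene-1,3,5-triol) | Oc1cc(O)cc(O)c1 | starting material
14 | di-tert-butyl (5-hydroxy-1,3-phenylene) bis(carbonate) | CC(C)(C)OC(=O)Oc1cc(O)cc(OC(=O)OC(C)(C)C)c1 | intermediate
15 | trimethyl orthoformate | COC(OC)OC | starting material
16 | 3,5-bis(tert-butoxycarbonyloxy)phenyl dimethyl orthoformate | COC(OC)Oc1cc(OC(=O)OC(C)(C)C)cc(OC(=O)OC(C)(C)C)c1 | intermediate
17 | methyl bis[3,5-bis(tert-butoxycarbonyloxy)phenyl] orthoformate | COC(Oc1cc(OC(=O)OC(C)(C)C)cc(OC(=O)OC(C)(C)C)c1)Oc1cc(OC(=O)OC(C)(C)C)cc(OC(=O)OC(C)(C)C)c1 | intermediate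
18 | [3,5-bis(tert-butoxycarbonyloxy)phenoxy](methoxy)methylium triflate | C[O+]=COc1cc(OC(=O)OC(C)(C)C)cc(OC(=O)OC(C)(C)C)c1.[O-]S(=O)(=O)C(F)(F)F | intermediate
19 | (3R,4R)-3-[(2S,3R,4R)-5,7-bis(tert-butoxycarbonyloxy)-2-methoxy-4-(4-methoxyphenyl)chroman-3-yl]-5,6,7,8-tetramethoxy-4-(4-methoxyphenyl)chroman-2-one | CO[C@H]1Oc2cc(OC(=O)OC(C)(C)C)cc(OC(=O)OC(C)(C)C)c2[C@@H](c2ccc(OC)cc2)[C@@H]1[C@@H]1C(=O)Oc2c(OC)c(OC)c(OC)c(OC)c2[C@H]1c1ccc(OC)cc1 | intermediate
20 | (3R,4R)-3-[(2S,3R,4R)-5,7-bis(tert-butoxycarbonyloxy)-2-hydroxy-4-(4-methoxyphenyl)chroman-3-yl]-5,6,7,8-tetramethoxy-4-(4-methoxyphenyl)chroman-2-one | O[C@H]1Oc2cc(OC(=O)OC(C)(C)C)cc(OC(=O)OC(C)(C)C)c2[C@@H](c2ccc(OC)cc2)[C@@H]1[C@@H]1C(=O)Oc2c(OC)c(OC)c(OC)c(OC)c2[C@H]1c1ccc(OC)cc1 | intermediate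
21 | (3R,3′R,4R,4′R)-5,7-bis(tert-butoxycarbonyloxy)-5′,6′,7′,8′-tetramethoxy-4,4′-bis(4-methoxyphenyl)-[3,3′-bichromane]-2,2′-dione | O=C1Oc2cc(OC(=O)OC(C)(C)C)cc(OC(=O)OC(C)(C)C)c2[C@@H](c2ccc(OC)cc2)[C@@H]1[C@@H]1C(=O)Oc2c(OC)c(OC)c(OC)c(OC)c2[C@H]1c1ccc(OC)cc1 | intermediate
22 | dilithium bis-enolate of 21 | [Li]OC1Oc2cc(OC(=O)OC(C)(C)C)cc(OC(=O)OC(C)(C)C)c2[C@@H](c2ccc(OC)cc2)C=1C1=C(O[Li])Oc2c(OC)c(OC)c(OC)c(OC)c2[C@H]1c1ccc(OC)cc1 | intermediate
23 | (3S,3′S,4R,4′R)-5,7-bis(tert-butoxycarbonyloxy)-5′,6′,7′,8′-tetramethoxy-4,4′-bis(4-methoxyphenyl)-[3,3′-bichromane]-2,2′-dione | O=C1Oc2cc(OC(=O)OC(C)(C)C)cc(OC(=O)OC(C)(C)C)c2[C@@H](c2ccc(OC)cc2)[C@H]1[C@H]1C(=O)Oc2c(OC)c(OC)c(OC)c(OC)c2[C@H]1c1ccc(OC)cc1 | intermediate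
24 | (3S,3′S,4R,4′R)-5,5′,6′,7,7′,8′-hexahydroxy-4,4′-bis(4-hydroxyphenyl)-[3,3′-bichromane]-2,2′-dione | O=C1Oc2cc(O)cc(O)c2[C@@H](c2ccc(O)cc2)[C@H]1[C@H]1C(=O)Oc2c(O)c(O)c(O)c(O)c2[C@H]1c1ccc(O)cc1 | target

Total step count: 11. Longest linear sequence: 8 steps (steps 1, 2, 3, 4, 8, 9, 10, 11).

Steps most likely to fail

Step 8. The ion may add to the wrong face of the alkene, or the ring may close only after bond rotation in the benzylic cation, and either process would give the C4 epimer of ring A. Partial loss of a carbonate to the Lewis acid, or methyl transfer from the ion before it meets the alkene, are further risks. The fallback sets out from 9 and comes back at 21. 5,7-Dihydroxycoumarin is bis-carbonated (Boc2O, DMAP) to 5,7-bis(tert-butoxycarbonyloxy)-2H-chromen-2-one F1, and Rh(acac)(C2H4)2/(R)-SEGPHOS-catalysed addition of 8 then gives (4R)-5,7-bis(tert-butoxycarbonyloxy)-4-(4-methoxyphenyl)chroman-2-one F2. The lithium enolates of 9 and F2 (F2 in excess; LiN(SiMe3)2, THF, −78 °C) are oxidised together with CuCl2 in an oxidative enolate cross-coupling. Each enolate should bond anti to its own C4 aryl group, so the cross-coupled product is the all-trans bis-lactone 21, to be separated from the two homodimers. In this fallback both C4 centres are set by the catalyst and no relay is needed.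

Step 10. The second deprotonation may stay incomplete, the protonation may proceed without face discrimination, or a carbonate may migrate from O5 to the C3 enolate carbon. The fallback sets out from 21 and comes back at 23. Bis-enolate 22 is oxidised with I2 at −78 °C to the tetrasubstituted alkene (3E,4R,4′R)-5,7-bis(tert-butoxycarbonyloxy)-5′,6′,7′,8′-tetramethoxy-4,4′-bis(4-methoxyphenyl)-[3,3′-bichromanylidene]-2,2′-dione F3. The 4R and 4′R aryl groups lie on one face of this (E)-alkene, so syn hydrogenation (H2, Pd/C, EtOAc) from the open face should place both new hydrogens anti to the aryl groups and give 23.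

Step 4. The lactone enolate may lose its aryloxide (ketene formation) before transmetallation, or the new double bond may migrate into conjugation with the lactone during the base equilibration. The fallback sets out from 9 and comes back at 12. Enolate alkylation (LiN(SiMe3)2, 2-bromo-1-(4-methoxyphenyl)ethanone, THF, −78 °C) should give the trans ketone (3S,4R)-5,6,7,8-tetramethoxy-4-(4-methoxyphenyl)-3-[2-(4-methoxyphenyl)-2-oxoethyl]chroman-2-one F4. Reduction with NaBH4 gives the benzylic alcohol (3S,4R)-3-[2-hydroxy-2-(4-methoxyphenyl)ethyl]-5,6,7,8-tetramethoxy-4-(4-methoxyphenyl)chroman-2-one F5 as a mixture of carbinol epimers. Acid-catalysed dehydration (TsOH, toluene, 80 °C) through the p-methoxybenzylic cation should then give the (E)-styrene 12.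

Further compounds
F1 | step 8 | 5,7-bis(tert-butoxycarbonyloxy)-2H-chromen-2-one | O=c1ccc2c(OC(=O)OC(C)(C)C)cc(OC(=O)OC(C)(C)C)cc2o1
F2 | step 8 | (4R)-5,7-bis(tert-butoxycarbonyloxy)-4-(4-methoxyphenyl)chroman-2-one | O=C1C[C@H](c2ccc(OC)cc2)c2c(OC(=O)OC(C)(C)C)cc(OC(=O)OC(C)(C)C)cc2O1
F3 | step 10 | (3E,4R,4′R)-5,7-bis(tert-butoxycarbonyloxy)-5′,6′,7′,8′-tetramethoxy-4,4′-bis(4-methoxyphenyl)-[3,3′-bichromanylidene]-2,2′-dione | O=C1Oc2cc(OC(=O)OC(C)(C)C)cc(OC(=O)OC(C)(C)C)c2[C@@H](c2ccc(OC)cc2)\C1=C1/C(=O)Oc2c(OC)c(OC)c(OC)c(OC)c2[C@H]1c1ccc(OC)cc1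
F4 | step 4 | (3S,4R)-5,6,7,8-tetramethoxy-4-(4-methoxyphenyl)-3-[2-(4-methoxyphenyl)-2-oxoethyl]chroman-2-one | O=C1[C@@H](CC(=O)c2ccc(OC)cc2)[C@H](c2ccc(OC)cc2)c2c(OC)c(OC)c(OC)c(OC)c2O1
F5 | step 4 | (3S,4R)-3-[2-hydroxy-2-(4-methoxyphenyl)ethyl]-5,6,7,8-tetramethoxy-4-(4-methoxyphenyl)chroman-2-one (carbinol epimers) | O=C1[C@@H](CC(O)c2ccc(OC)cc2)[C@H](c2ccc(OC)cc2)c2c(OC)c(OC)c(OC)c(OC)c2O1
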